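**Strategy.** The route rests on cutting the C4–C5 bond, which is at once the carbon–carbon bond of the oxirane and a ring bond of the ten-membered carbocycle (germacranolide numbering). Because C3 and C6 are cis on the oxirane, this bond is made as a (Z)-trisubstituted alkene by ring-closing metathesis of a seco-diene in which the preformed butenolide (C6–C7–C11–C12–O) holds the C5 vinyl group and the C8 side chain on adjacent ring atoms; one operation closes the cyclodecene and fixes the cis geometry that a reagent-controlled epoxidation then converts into the (4S,5R)-epoxide. The exocyclic C10=C14 methylene is masked as a phenylthiomethyl group and the C8 ester as a silyl ether so that only two alkenes can react.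

Key step: step 9

Numbering used below: C1 ketone carbon; C2, C3 methylenes; C4 (methyl C15) and C5 oxirane carbons; C6 lactone carbinol; C7=C11 butenolide alkene; C8 ester carbinol; C9 methylene; C10 (exocyclic C14); C12 lactone carbonyl; C13 acetoxymethyl carbon.

Assumption: the ligand enantiomers named in steps 4 and 7 are those expected to give the 4S carbinol of 9 and the 8R carbinol of 14; the sense would be checked by Mosher ester analysis on the first run and the antipodal ligand used if it is opposite.

**Step 1**
Reactants: 1 diethyl (3,3-diethoxypropyl)phosphonate; 2 ethyl 4-methylpent-4-enoate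
Product: 3 diethyl (1,1-diethoxy-7-methyl-4-oxooct-7-en-3-yl)phosphonate
Conditions: LiN(iPr)2 (2.2 equiv), THF, −78 °C; then 2, −78 to 0 °C; aq. NH4Cl
Reagents that add atoms: none
Why: Acylation of an α-lithiated alkylphosphonate by an ester (Claisen-type phosphonate acylation) should give the racemic α-substituted β-keto phosphonate, the second equivalent of base holding the product as its enolate.

**Step 2**
Reactants: 3 diethyl (1,1-diethoxy-7-methyl-4-oxooct-7-en-3-yl)phosphonate
Product: 4 1,1-diethoxy-7-methyl-3-methylideneoct-7-en-4-one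
Conditions: 37% aq. CH2O, K2CO3, THF, rt
Reagents that add atoms: formaldehyde, C=O
Why: Horner–Wadsworth–Emmons olefination of the β-keto phosphonate with formaldehyde should place the methylene at C10 only, with no ambiguity between the two α-positions of the ketone.

**Step 3**
Reactants: 4 1,1-diethoxy-7-methyl-3-methylideneoct-7-en-4-one
Product: 6 7-methyl-4-oxo-3-[(phenylsulfanyl)methyl]oct-7-enal, via sulfide acetal 5 (not isolated)
Conditions: PhSH, Et3N (cat.), CH2Cl2, 0 °C to rt; then 1 M HCl, THF, rt
Reagents that add atoms: thiophenol, Sc1ccccc1; water, O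
Why: Thia-Michael addition masks the metathesis-active α-methylene ketone as a β-phenylthio ketone and mild acetal hydrolysis then frees the aldehyde; the sulfide-bearing carbon is racemic and returns to sp2 in step 12.

**Step 4**
Reactants: 7 acrolein; 8 methyl propiolate
Product: 9 methyl (4S)-4-hydroxyhex-5-en-2-ynoate
Conditions: (R,R)-ProPhenol (20 mol%), Me2Zn, toluene, 0 °C
Reagents that add atoms: none
Why: Zinc–ProPhenol-catalysed asymmetric alkynylation of an enal, a favourable substrate class for this reaction, should set the future C6 carbinol by ligand control of the aldehyde face.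

**Step 5**
Reactants: 9 methyl (4S)-4-hydroxyhex-5-en-2-ynoate
Product: 12 (5S)-5-ethenyl-3-(hydroxymethyl)-4-iodofuran-2(5H)-one, via kinetic Z iodo-aldol adduct 10 (not isolated), via E iodo-aldol adduct 11 (not isolated)
Conditions: MgI2 (1.5 equiv), (CH2O)n, CH2Cl2, 0 °C to rt; then TsOH·H2O (cat.), rt
Reagents that add atoms: magnesium iodide, [Mg+2].[I-].[I-]; formaldehyde, C=O
Why: Iodide conjugate addition to the ynoate gives a magnesium allenolate that adds to formaldehyde (β-iodo Morita–Baylis–Hillman, or halo-aldol, reaction), and reversible iodide addition–elimination should equilibrate the alkene geometry so that the E isomer, whose C6 hydroxyl is cis to the ester, is drained irreversibly by lactonization.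

**Step 6**
Reactants: 12 (5S)-5-ethenyl-3-(hydroxymethyl)-4-iodofuran-2(5H)-one
Product: 13 [(5S)-5-ethenyl-4-iodo-2-oxo-2,5-dihydrofuran-3-yl]methyl acetate
Conditions: Ac2O, pyridine, CH2Cl2, 0 °C
Reagents that add atoms: acetic anhydride, CC(=O)OC(C)=O
Why: O-Acetylation of the primary allylic alcohol installs the C13 acetate of the target, run cold to avoid deprotonation of the acidic C6–H.

**Step 7**
Reactants: 13 [(5S)-5-ethenyl-4-iodo-2-oxo-2,5-dihydrofuran-3-yl]methyl acetate; 6 7-methyl-4-oxo-3-[(phenylsulfanyl)methyl]oct-7-enal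
Product: 14 {(5S)-5-ethenyl-4-[(1R)-1-hydroxy-7-methyl-4-oxo-3-[(phenylsulfanyl)methyl]oct-7-en-1-yl]-2-oxo-2,5-dihydrofuran-3-yl}methyl acetate
Conditions: CrCl2 (3 equiv), NiCl2 (cat.), (S)-4-isopropyl-2-(2-methanesulfonamidophenyl)oxazoline-type ligand (3.3 equiv), Et3N, THF, rt
Reagents that add atoms: none
Why: Asymmetric Nozaki–Hiyama–Kishi coupling, in which zerovalent nickel inserts into the C–I bond, transmetalation gives a vinyl species of trivalent chromium that adds to the aldehyde but not to the ketone, and the chiral sulfonamide–oxazoline ligand on chromium should control the aldehyde face to give the 8R carbinol (mixture of epimers at the sulfide-bearing carbon, of no consequence).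

**Step 8**
Reactants: 14 (the alcohol from step 7)
Product: 15 {(5S)-4-[(1R)-1-[(tert-butyldimethylsilyl)oxy]-7-methyl-4-oxo-3-[(phenylsulfanyl)methyl]oct-7-en-1-yl]-5-ethenyl-2-oxo-2,5-dihydrofuran-3-yl}methyl acetate
Conditions: TBSCl, imidazole, DMF, rt
Reagents that add atoms: tert-butyldimethylsilyl chloride, CC(C)(C)[Si](C)(C)Cl
Why: Silylation of the C8 hydroxyl keeps a methacrylate alkene out of the metathesis step and prevents hemiketal formation with the C1 ketone.

**Step 9**
Reactants: 15 (the silyl ether from step 8)
Product: 16 (4Z,6S,8R)-13-acetoxy-8-[(tert-butyldimethylsilyl)oxy]-1-oxo-14-(phenylsulfanyl)germacra-4,7(11)-dien-12,6-olide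
Conditions: second-generation Hoveyda–Grubbs catalyst (10 mol%), 1,4-benzoquinone (10 mol%), toluene, 80 °C, 1 mM, slow addition
Reagents that add atoms: none
Why: Ring-closing olefin metathesis: the ruthenium alkylidene loads on the monosubstituted C5 vinyl group, undergoes intramolecular [2+2] cycloaddition with the 1,1-disubstituted C4 isopropenyl alkene and cycloreverts to the C4=C5 double bond with loss of ethylene (Chauvin mechanism). The closest known reaction type is ring-closing metathesis of seco-dienes to (Z)-trisubstituted alkenes in ten-membered carbocycles of germacranolide and heliangolide frameworks. One ring is closed, the ten-membered carbocycle C1–C10, by alkene–alkene metathesis at high dilution; no other ring forms. No stereocenter is created; the new stereo-element is the C4=C5 geometry, expected to be Z (C3 and C6 cis, as the cis-substituted oxirane requires) because medium rings form through the less strained cis-metallacyclobutane. The step needs cyclization over oligomerization, secured by 1 mM concentration and by the butenolide that holds the C5 vinyl group and the C8 chain on the adjacent atoms C6 and C7, and it needs reaction of only the two intended alkenes, secured because C7=C11 is tetrasubstituted and inert while the C10=C14 methylene and the methacrylate are absent (CH2SPh and OTBS).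

**Step 10**
Reactants: 16 (the macrocyclic silyl ether)
Product: 17 (4Z,6S,8R)-13-acetoxy-8-hydroxy-1-oxo-14-(phenylsulfanyl)germacra-4,7(11)-dien-12,6-olide
Conditions: HF·pyridine, THF, 0 °C to rt
Reagents that add atoms: none
Why: Acidic fluoride desilylation frees the C8 hydroxyl without exposing the base-sensitive C6–H of the butenolide to fluoride base.

**Step 11**
Reactants: 17 (the C8 alcohol)
Product: 18 (4Z,6S,8R)-13-acetoxy-8-(methacryloyloxy)-1-oxo-14-(phenylsulfanyl)germacra-4,7(11)-dien-12,6-olide
Conditions: methacrylic anhydride, Et3N, DMAP (cat.), CH2Cl2, 0 °C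
Reagents that add atoms: methacrylic anhydride, C=C(C)C(=O)OC(=O)C(C)=C
Why: DMAP-catalysed acylation of the secondary alcohol installs the C8 methacrylate with retention at C8.

**Step 12**
Reactants: 18 (the methacrylate sulfide)
Product: 20 (4Z,6S,8R)-13-acetoxy-8-(methacryloyloxy)-1-oxogermacra-4,7(11),10(14)-trien-12,6-olide, via sulfoxide 19 (not isolated)
Conditions: mCPBA (1.0 equiv), CH2Cl2, −78 °C; then CaCO3, toluene, 60 °C
Reagents that add atoms: none
Why: Sulfide oxidation is far faster than alkene epoxidation at −78 °C, and thermal syn-elimination of the β-keto sulfoxide can only remove the C10 hydrogen, which should unveil the C10=C14 methylene regiospecifically.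

**Step 13**
Reactants: 20 (the trienolide)
Product: 21 (4S,5R,6R,8R)-13-acetoxy-4,5-epoxy-8-(methacryloyloxy)-1-oxogermacra-7(11),10(14)-dien-12,6-olide (target)
Conditions: 1,2:4,5-di-O-isopropylidene-β-D-erythro-2,3-hexodiulo-2,6-pyranose (D-fructose-derived ketone, 0.5 equiv), KHSO5 (Oxone), NaHCO3, MeCN/dimethoxymethane–aq. Na2EDTA, 0 °C, pH 8
Reagents that add atoms: potassium peroxymonosulfate, [K+].[O-]S(=O)(=O)OO
Why: Shi epoxidation, in which the chiral dioxirane transfers oxygen through a spiro transition state; by the model that gives (R,R)-1-phenylcyclohexene oxide, the Z-trisubstituted C4=C5 alkene (the only electron-rich alkene) should be attacked on the face that gives the (4S,5R)-oxirane, while the enone, methacrylate and butenolide alkenes are too electron-poor to react.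

**Compound list**

1 | diethyl (3,3-diethoxypropyl)phosphonate | CCOC(CCP(=O)(OCC)OCC)OCC | starting material
2 | ethyl 4-methylpent-4-enoate | CCOC(=O)CCC(C)=C | starting material
3 | diethyl (1,1-diethoxy-7-methyl-4-oxooct-7-en-3-yl)phosphonate (racemic) | CCOC(OCC)CC(P(=O)(OCC)OCC)C(=O)CCC(C)=C | intermediate
4 | 1,1-diethoxy-7-methyl-3-methylideneoct-7-en-4-one | CCOC(OCC)CC(=C)C(=O)CCC(C)=C | intermediate
5 | 1,1-diethoxy-7-methyl-3-[(phenylsulfanyl)methyl]oct-7-en-4-one (racemic, not isolated) | CCOC(OCC)CC(CSc1ccccc1)C(=O)CCC(C)=C | intermediate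
6 | 7-methyl-4-oxo-3-[(phenylsulfanyl)methyl]oct-7-enal (racemic) | O=CCC(CSc1ccccc1)C(=O)CCC(C)=C | intermediate
7 | acrolein | C=CC=O | starting material
8 | methyl propiolate | C#CC(=O)OC | starting material
9 | methyl (4S)-4-hydroxyhex-5-en-2-ynoate | C=C[C@H](O)C#CC(=O)OC | intermediate
10 | methyl (2Z,4S)-4-hydroxy-2-(hydroxymethyl)-3-iodohexa-2,5-dienoate (not isolated) | C=C[C@H](O)/C(I)=C(\CO)C(=O)OC | intermediate
11 | methyl (2E,4S)-4-hydroxy-2-(hydroxymethyl)-3-iodohexa-2,5-dienoate (not isolated) | C=C[C@H](O)/C(I)=C(/CO)C(=O)OC | intermediate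
12 | (5S)-5-ethenyl-3-(hydroxymethyl)-4-iodofuran-2(5H)-one | C=C[C@@H]1OC(=O)C(CO)=C1I | intermediate
13 | [(5S)-5-ethenyl-4-iodo-2-oxo-2,5-dihydrofuran-3-yl]methyl acetate | C=C[C@@H]1OC(=O)C(COC(C)=O)=C1I | intermediate
14 | {(5S)-5-ethenyl-4-[(1R)-1-hydroxy-7-methyl-4-oxo-3-[(phenylsulfanyl)methyl]oct-7-en-1-yl]-2-oxo-2,5-dihydrofuran-3-yl}methyl acetate (epimers at the sulfide-bearing carbon) | C=C[C@@H]1OC(=O)C(COC(C)=O)=C1[C@H](O)CC(CSc2ccccc2)C(=O)CCC(C)=C | intermediate
15 | tert-butyldimethylsilyl ether of 14 at the (1R)-carbinol | C=C[C@@H]1OC(=O)C(COC(C)=O)=C1[C@H](O[Si](C)(C)C(C)(C)C)CC(CSc2ccccc2)C(=O)CCC(C)=C | intermediate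
16 | (4Z,6S,8R)-13-acetoxy-8-[(tert-butyldimethylsilyl)oxy]-1-oxo-14-(phenylsulfanyl)germacra-4,7(11)-dien-12,6-olide (C10 epimers) | CC(C)(C)[Si](C)(C)O[C@@H]1CC(CSc3ccccc3)C(=O)CC/C(C)=C\[C@@H]2OC(=O)C(COC(C)=O)=C21 | intermediate
17 | (4Z,6S,8R)-13-acetoxy-8-hydroxy-1-oxo-14-(phenylsulfanyl)germacra-4,7(11)-dien-12,6-olide (C10 epimers) | O[C@@H]1CC(CSc3ccccc3)C(=O)CC/C(C)=C\[C@@H]2OC(=O)C(COC(C)=O)=C21 | intermediate
18 | (4Z,6S,8R)-13-acetoxy-8-(methacryloyloxy)-1-oxo-14-(phenylsulfanyl)germacra-4,7(11)-dien-12,6-olide (C10 epimers) | C=C(C)C(=O)O[C@@H]1CC(CSc3ccccc3)C(=O)CC/C(C)=C\[C@@H]2OC(=O)C(COC(C)=O)=C21 | intermediate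
19 | S-oxide of 18 (14-phenylsulfinyl compound, not isolated) | C=C(C)C(=O)O[C@@H]1CC(CS(=O)c3ccccc3)C(=O)CC/C(C)=C\[C@@H]2OC(=O)C(COC(C)=O)=C21 | intermediate
20 | (4Z,6S,8R)-13-acetoxy-8-(methacryloyloxy)-1-oxogermacra-4,7(11),10(14)-trien-12,6-olide | C=C(C)C(=O)O[C@@H]1CC(=C)C(=O)CC/C(C)=C\[C@@H]2OC(=O)C(COC(C)=O)=C21 | intermediate
21 | (4S,5R,6R,8R)-13-acetoxy-4,5-epoxy-8-(methacryloyloxy)-1-oxogermacra-7(11),10(14)-dien-12,6-olide | C=C(C)C(=O)O[C@@H]1CC(=C)C(=O)CC[C@]2(C)O[C@@H]2[C@@H]2OC(=O)C(COC(C)=O)=C21 | target

**Step count and risks**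

Total step count: 13. Longest linear sequence: 10 steps (steps 1–3 then 7–13, or steps 4–6 then 7–13).

Steps most likely to fail:

1. Step 9 (ring-closing metathesis). Oligomerization may outrun closure of the strained ring, the hindered isopropenyl alkene may fail to enter the metallacycle, or E and Z isomers may form together. Fallback with a temporary ring, setting out from 14 and returning at 17: treatment of 14 with MeOH, CH(OMe)3 and PPTS should tie the C8 hydroxyl to the C1 ketone as the cyclic methyl ketal F1 (a 2-methoxytetrahydrofuran). Metathesis of F1 with the same catalyst then has to close only a nine-membered oxa-bridged ring, the oxabicyclo[6.2.1]undecene pattern, and should give the bridged bicyclic ketal F2. Hydrolysis with PPTS in acetone/water opens the ketal to the hydroxy ketone 17; steps 8 and 10 are not needed on this path.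

2. Step 5 (iodo-aldol and lactonization). The kinetic Z adduct may not equilibrate to the E isomer, so lactonization stalls, or simple hydroiodination may compete with the aldol step. Fallback that separates the events, setting out from 9 and returning at 13: silylation of 9 (TBSCl, imidazole) gives the silyl ether F3. MgI2 and formaldehyde at −20 °C give the kinetic (Z)-iodo-aldol adduct F4, which is isolated, and acetylation gives the acetate F5. HF·pyridine frees the hydroxy ester F6, and radical-catalysed alkene isomerization (PhSSPh cat., visible light, or I2 cat.) with irreversible lactonization of the E isomer should give 13.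

3. Step 13 (epoxidation). Facial selectivity may be poor if the face preferred by the chiral dioxirane is the transannularly shielded face of the cyclodecene, so that substrate and reagent control oppose each other. Fallback by two-step oxygen delivery with inversion, setting out from 20 and returning at 21: NBS in THF/water at 0 °C forms the bromonium ion on the accessible face and water opens it at C4 from the other side, giving the anti bromohydrin F7. Ag2O in CH2Cl2 then closes the oxirane by displacement of bromide, which puts the oxygen on the face opposite to the one reached by direct electrophilic attack.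

**Further compounds**

F1 | step 9 | cyclic methyl ketal of 14 (2-methoxytetrahydrofuran from O8 and C1, ketal epimers) | C=C[C@@H]1OC(=O)C(COC(C)=O)=C1[C@H]1CC(CSc2ccccc2)C(OC)(CCC(C)=C)O1
F2 | step 9 | (4Z)-cyclized bridged ketal (1-methoxy-1,8-epoxy analogue of 17) | COC12CC/C(C)=C\[C@@H]3OC(=O)C(COC(C)=O)=C3[C@@H](CC1CSc1ccccc1)O2
F3 | step 5 | methyl (4S)-4-[(tert-butyldimethylsilyl)oxy]hex-5-en-2-ynoate | C=C[C@H](O[Si](C)(C)C(C)(C)C)C#CC(=O)OC
F4 | step 5 | methyl (2Z,4S)-4-[(tert-butyldimethylsilyl)oxy]-2-(hydroxymethyl)-3-iodohexa-2,5-dienoate | C=C[C@H](O[Si](C)(C)C(C)(C)C)/C(I)=C(\CO)C(=O)OC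
F5 | step 5 | methyl (2Z,4S)-2-(acetoxymethyl)-4-[(tert-butyldimethylsilyl)oxy]-3-iodohexa-2,5-dienoate | C=C[C@H](O[Si](C)(C)C(C)(C)C)/C(I)=C(\COC(C)=O)C(=O)OC
F6 | step 5 | methyl (2Z,4S)-2-(acetoxymethyl)-4-hydroxy-3-iodohexa-2,5-dienoate | C=C[C@H](O)/C(I)=C(\COC(C)=O)C(=O)OC
F7 | step 13 | (4S,5S,6R,8R)-13-acetoxy-5-bromo-4-hydroxy-8-(methacryloyloxy)-1-oxogermacra-7(11),10(14)-dien-12,6-olide | C=C(C)C(=O)O[C@@H]1CC(=C)C(=O)CC[C@](C)(O)[C@@H](Br)[C@@H]2OC(=O)C(COC(C)=O)=C21
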